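**Retrosynthetic overview** (eremophilane numbering: ring A = C1–C5 and C10, ring B = C5–C10, C11 = side-chain CH, C12 = ester carbon)
1. The side chain is cut at C7–C11, giving α-iodoenone 26 and racemic methyl 2-chloropropanoate; an enantioconvergent nickel coupling sets C11, and the angelate is put on the C3 hydroxyl just before.
2. The C6=C7–C8(=O) enone comes from cycloadduct 19 by desilylation, oxidation at C8 and reductive removal of the C9 sulfonyl group.
3. The strategy rests on ring B: its C6=C7 double bond, lying between quaternary C5 and oxygenated C8, is the cyclohexene of an intramolecular Diels–Alder adduct of a (1E,3Z) C8(OSiEt3)=C7–C6=C5 diene and a C9=C10 (E)-vinyl sulfone joined through C4–C3–C2–C1. Rings B and A form together in that step and no ring is made afterwards.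
4. Triene 18 comes from β,γ-unsaturated aldehyde 17 by silylation. The vinyl sulfone comes from a C10 aldehyde, the (Z)-C5=C6 bond from hydroxyl-directed methylmagnesiation of alkynol 10, C7–C8 from oxirane, and C3/C4 from an anti-selective propargylation of 4,4-dimethoxybutanal with the mesylate of (S)-but-3-yn-2-ol.

Key step: step 11

In step 17 the enantiomer of the bis(oxazoline) is chosen to give the (R) configuration at C11.

**Route**

Step 1
Reactants: 1 methyl 4,4-dimethoxybutanoate
Product: 2 4,4-dimethoxybutanal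
Conditions: i-Bu2AlH (1.05 equiv), CH2Cl2, −78 °C; aq. potassium sodium tartrate
Reagents that add atoms: none
Why: Partial ester reduction, in which the tetrahedral aluminium alkoxide formed at −78 °C releases the aldehyde only on work-up and the dimethyl acetal is inert to hydride.

Step 2
Reactants: 3 (2S)-but-3-yn-2-ol
Product: 4 (2S)-but-3-yn-2-yl methanesulfonate
Conditions: MsCl, Et3N, CH2Cl2, −78 to 0 °C
Reagents that add atoms: methanesulfonyl chloride, CS(=O)(=O)Cl
Why: O-Sulfonylation of the secondary propargylic alcohol leaves the C–O bond and so the (S) configuration untouched and installs the leaving group for the propargylation.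

Step 3
Reactants: 2 4,4-dimethoxybutanal; 4 (2S)-but-3-yn-2-yl methanesulfonate
Product: 6 (3R,4S)-7,7-dimethoxy-3-methylhept-1-yn-4-ol, via allenylzinc reagent 5 (not isolated)
Conditions: Pd(OAc)2 (5 mol %), PPh3 (5 mol %), Et2Zn (3 equiv), THF, −78 to −20 °C; aq. NH4Cl
Reagents that add atoms: none
Why: Marshall propargylation, in which zerovalent palladium formed in situ ionises the mesylate in an anti SN2' sense, Et2Zn transmetalates to the (M)-allenylzinc 5, and its SE2' addition to the aldehyde through a closed transition state sets C4 as (R) by chirality transfer from 4 with overall inversion and C3 as (S) by the anti preference of that transition state.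

Step 4
Reactants: 6 (3R,4S)-7,7-dimethoxy-3-methylhept-1-yn-4-ol
Product: 7 tert-butyl{[(3R,4S)-7,7-dimethoxy-3-methylhept-1-yn-4-yl]oxy}dimethylsilane
Conditions: TBSCl, imidazole, DMF, rt to 40 °C
Reagents that add atoms: tert-butyldimethylsilyl chloride, CC(C)(C)[Si](C)(C)Cl
Why: Imidazole-promoted silylation of the secondary alcohol, chosen over a silyl triflate because the triflate would ionise the dimethyl acetal.

Step 5
Reactants: 7 tert-butyl{[(3R,4S)-7,7-dimethoxy-3-methylhept-1-yn-4-yl]oxy}dimethylsilane; 8 oxirane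
Product: 10 (5R,6S)-6-[(tert-butyldimethylsilyl)oxy]-9,9-dimethoxy-5-methylnon-3-yn-1-ol, via lithium acetylide 9 (not isolated)
Conditions: n-BuLi, THF, −78 °C; then oxirane, DMPU, −78 °C to rt; aq. NH4Cl
Reagents that add atoms: none
Why: Deprotonation of the terminal alkyne and SN2 opening of oxirane by the acetylide add C7 and C8 and free the primary hydroxyl that directs the next step, without a Lewis acid that could attack the acetal.

Step 6
Reactants: 10 (5R,6S)-6-[(tert-butyldimethylsilyl)oxy]-9,9-dimethoxy-5-methylnon-3-yn-1-ol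
Product: 12 (3Z,5R,6S)-6-[(tert-butyldimethylsilyl)oxy]-9,9-dimethoxy-4,5-dimethylnon-3-en-1-ol, via alkenylmagnesium alkoxide 11 (not isolated)
Conditions: Fe(acac)3 (0.2 equiv), MeMgBr (5 equiv), THF, −78 to 0 °C; aq. NH4Cl
Reagents that add atoms: methylmagnesium bromide, C[Mg]Br
Why: Iron-catalysed hydroxyl-directed carbomagnesiation of a homopropargylic alcohol, in which the C8 magnesium alkoxide delivers methyl to the distal alkyne carbon C5 and the metal to C6 in a syn sense through the five-membered chelate 11, so that protonation gives the (Z)-alkene with C4 and C7 cis, while the silylated C3 oxygen cannot direct.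

Step 7
Reactants: 12 (3Z,5R,6S)-6-[(tert-butyldimethylsilyl)oxy]-9,9-dimethoxy-4,5-dimethylnon-3-en-1-ol
Product: 13 (4S,5R,6Z)-4-[(tert-butyldimethylsilyl)oxy]-9-hydroxy-5,6-dimethylnon-6-enal
Conditions: PPTS (0.2 equiv), acetone/H2O (9:1), 45 °C
Reagents that add atoms: water, O
Why: Mild acid-catalysed acetal hydrolysis unmasks the C10 aldehyde under conditions that a hindered secondary TBS ether and the trisubstituted alkene tolerate.

Step 8
Reactants: 13 (4S,5R,6Z)-4-[(tert-butyldimethylsilyl)oxy]-9-hydroxy-5,6-dimethylnon-6-enal; 14 diethyl [(phenylsulfonyl)methyl]phosphonate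
Product: 16 (3Z,5R,6S,9E)-6-[(tert-butyldimethylsilyl)oxy]-4,5-dimethyl-10-(phenylsulfonyl)deca-3,9-dien-1-ol, via lithiated phosphonate 15 (not isolated)
Conditions: 14, LiN(SiMe3)2, THF, 0 °C; then 13, 0 °C to rt
Reagents that add atoms: none
Why: Horner–Wadsworth–Emmons olefination with the preformed stabilised carbanion gives the (E)-vinyl sulfone, and that carbanion is too weakly basic to deprotonate the free primary alcohol.

Step 9
Reactants: 16 (3Z,5R,6S,9E)-6-[(tert-butyldimethylsilyl)oxy]-4,5-dimethyl-10-(phenylsulfonyl)deca-3,9-dien-1-ol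
Product: 17 (3Z,5R,6S,9E)-6-[(tert-butyldimethylsilyl)oxy]-4,5-dimethyl-10-(phenylsulfonyl)deca-3,9-dienal
Conditions: Dess–Martin periodinane, NaHCO3, CH2Cl2, 0 °C
Reagents that add atoms: none
Why: Buffered Dess–Martin oxidation gives the β,γ-unsaturated aldehyde without acid or base strong enough to move the C5=C6 bond into conjugation or to erode its (Z) geometry.

Step 10
Reactants: 17 (3Z,5R,6S,9E)-6-[(tert-butyldimethylsilyl)oxy]-4,5-dimethyl-10-(phenylsulfonyl)deca-3,9-dienal
Product: 18 (1E,3Z,5R,6S,9E)-6-[(tert-butyldimethylsilyl)oxy]-4,5-dimethyl-10-(phenylsulfonyl)-1-[(triethylsilyl)oxy]deca-1,3,9-triene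
Conditions: Et3SiOTf, Et3N, Et2O, −78 to 0 °C
Reagents that add atoms: triethylsilyl trifluoromethanesulfonate, CC[Si](CC)(CC)OS(=O)(=O)C(F)(F)F
Why: Soft enolisation (O-silylation of the aldehyde, then removal of the doubly activated C7–H by Et3N) gives the conjugated silyl dienol ether with the (Z)-C5=C6 bond retained and the new C7=C8 bond expected mainly (E) from the extended conformer, as for other 1-silyloxybutadienes.

Step 11
Reactants: 18 (1E,3Z,5R,6S,9E)-6-[(tert-butyldimethylsilyl)oxy]-4,5-dimethyl-10-(phenylsulfonyl)-1-[(triethylsilyl)oxy]deca-1,3,9-triene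
Product: 19 (1R,2S,4aR,5R,6S,8aS)-6-[(tert-butyldimethylsilyl)oxy]-4a,5-dimethyl-1-(phenylsulfonyl)-2-[(triethylsilyl)oxy]-1,2,4a,5,6,7,8,8a-octahydronaphthalene (cis-fused)
Conditions: PhMe (0.01 M), BHT (0.1 equiv), base-washed sealed tube, 130 °C
Reagents that add atoms: none
Why: This is a thermal intramolecular Diels–Alder reaction of a 1,7,9-decatriene, concerted but asynchronous, in which the nucleophilic diene terminus C5 bonds to the sulfone β-carbon C10 and C8 bonds to C9; the closest known reactions are the thermal cyclisations of (Z)-diene decatrienes to cis-fused octalins and of trienes carrying a vinyl sulfone dienophile. Ring B is closed as the new cyclohexene by the two σ-bonds of the cycloaddition, and ring A is closed in the same event through the four-carbon tether C4–C3–C2–C1 when C5–C10 forms (fused mode, tether on the diene terminus). The tether is the inside substituent of the (Z)-configured C5 terminus, so C10 can be reached only from a transition state with the tether exo; this fixes the cis fusion at C5/C10 and places the sulfonyl group endo, so that C9 follows from the (E) geometry of the dienophile and C8 from the (E) geometry of the enol ether by suprafacial addition. The absolute sense at C5 and C10 is relayed from C4: allylic 1,3-strain against the C7–H keeps the small C4–H eclipsed with the C5=C6 bond, C3 then lies on one diene face and delivers the dienophile to it, and the C4 and C5 methyl groups end up cis, at the price of a pseudo-axial C3 silyloxy group. The step needs this facial selectivity and a rate that outruns the 1,5-hydrogen shift from C4 to C8 that is open to a (Z)-diene; pairing the electron-rich silyloxy diene with the electron-poor sulfone is meant to keep the temperature below that threshold, and dilute acid-free conditions protect the dienol ether.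

Step 12
Reactants: 19 cis-fused cycloadduct as named in step 11
Product: 20 (1R,2S,4aR,5R,6S,8aS)-4a,5-dimethyl-1-(phenylsulfonyl)-1,2,4a,5,6,7,8,8a-octahydronaphthalene-2,6-diol
Conditions: Bu4NF, AcOH, THF, rt to 45 °C
Reagents that add atoms: none
Why: Fluoride cleaves both silyl ethers through Si–F bond formation, and the acetic acid buffer keeps the medium too weakly basic for retro-aldol cleavage of the β-hydroxy sulfone.

Step 13
Reactants: 20 (1R,2S,4aR,5R,6S,8aS)-4a,5-dimethyl-1-(phenylsulfonyl)-1,2,4a,5,6,7,8,8a-octahydronaphthalene-2,6-diol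
Product: 21 (1R,4aR,5R,6S,8aS)-6-hydroxy-4a,5-dimethyl-1-(phenylsulfonyl)-4a,5,6,7,8,8a-hexahydronaphthalen-2(1H)-one
Conditions: MnO2 (excess), CH2Cl2, rt
Reagents that add atoms: none
Why: MnO2 oxidises the allylic C8 alcohol chemoselectively and leaves the saturated C3 alcohol, giving the enone whose carbonyl now activates the C9–S bond.

Step 14
Reactants: 21 (1R,4aR,5R,6S,8aS)-6-hydroxy-4a,5-dimethyl-1-(phenylsulfonyl)-4a,5,6,7,8,8a-hexahydronaphthalen-2(1H)-one
Product: 22 (4aR,5R,6S,8aR)-6-hydroxy-4a,5-dimethyl-4a,5,6,7,8,8a-hexahydronaphthalen-2(1H)-one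
Conditions: Al(Hg), THF/H2O (9:1), 0 °C to rt
Reagents that add atoms: none
Why: Reductive desulfonylation of a β-keto sulfone by electron transfer expels sulfinate, and the cross-conjugated enolate is protonated at C9, which returns the enone with C6=C7 in place and no epimerisable centre touched.

Step 15
Reactants: 22 (4aR,5R,6S,8aR)-6-hydroxy-4a,5-dimethyl-4a,5,6,7,8,8a-hexahydronaphthalen-2(1H)-one; 23 angelic acid [(2Z)-2-methylbut-2-enoic acid]
Product: 25 (1R,2S,4aR,8aR)-1,8a-dimethyl-6-oxo-1,2,3,4,4a,5,6,8a-octahydronaphthalen-2-yl (2Z)-2-methylbut-2-enoate, via mixed anhydride 24 (not isolated)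
Conditions: 23, 2,4,6-trichlorobenzoyl chloride, Et3N, PhMe, rt; then 22, PhMe, 80 °C
Reagents that add atoms: none
Why: Yamaguchi-type acylation through the mixed trichlorobenzoic anhydride 24 without a nucleophilic catalyst esterifies the hindered C3 alcohol at the angeloyl carbonyl and avoids the addition–elimination path that turns angelates into tiglates.

Step 16
Reactants: 25 (1R,2S,4aR,8aR)-1,8a-dimethyl-6-oxo-1,2,3,4,4a,5,6,8a-octahydronaphthalen-2-yl (2Z)-2-methylbut-2-enoate
Product: 26 (1R,2S,4aR,8aS)-7-iodo-1,8a-dimethyl-6-oxo-1,2,3,4,4a,5,6,8a-octahydronaphthalen-2-yl (2Z)-2-methylbut-2-enoate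
Conditions: I2, pyridine/CH2Cl2 (1:1), 0 °C to rt, dark
Reagents that add atoms: iodine, II
Why: Pyridine-mediated α-iodination of the enone (conjugate addition of pyridine at C6, iodination of the enolate at C7, elimination) gives the 2-iodoenone, while the α-substituted angelate alkene cannot react this way and exclusion of light prevents iodine-atom (Z) to (E) isomerisation.

Step 17
Reactants: 26 (1R,2S,4aR,8aS)-7-iodo-1,8a-dimethyl-6-oxo-1,2,3,4,4a,5,6,8a-octahydronaphthalen-2-yl (2Z)-2-methylbut-2-enoate; 27 methyl 2-chloropropanoate (racemic)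
Product: 28 methyl (2R)-2-[(4aR,7S,8R,8aR)-8,8a-dimethyl-7-{[(2Z)-2-methylbut-2-enoyl]oxy}-3-oxo-3,4,4a,5,6,7,8,8a-octahydronaphthalen-2-yl]propanoate (CNP0323033.1)
Conditions: NiBr2(dme) (10 mol %), 2,2'-(cyclopropane-1,1-diyl)bis(cis-3a,8a-dihydro-8H-indeno[1,2-d]oxazole) (12 mol %, the antipode that furnishes the (2R) product), Mn powder (3 equiv), NaI (0.5 equiv), DMA, 0 °C
Reagents that add atoms: none
Why: Proposed new method: nickel-catalysed enantioconvergent reductive cross-coupling of an alkenyl iodide with a racemic α-chloro ester, in which the iodoenone adds oxidatively to zerovalent nickel bearing the chiral bis(oxazoline), halogen abstraction from 27 (after partial chloride–iodide exchange) gives a planar α-ester radical so that both enantiomers of 27 converge, radical capture and reductive elimination from trivalent nickel form C7–C11 with the ligand deciding the C11 configuration, and Mn returns nickel to the low-valent state under neutral conditions that should not epimerise C11; the closest known reactions are the nickel/bis(oxazoline) reductive couplings of alkenyl bromides with racemic benzylic chlorides and of aryl iodides with racemic α-chloro esters, and a 2-iodoenone has not been shown as the partner.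

**Compound list**
1 | methyl 4,4-dimethoxybutanoate | COC(=O)CCC(OC)OC | starting material
2 | 4,4-dimethoxybutanal | O=CCCC(OC)OC | intermediate
3 | (2S)-but-3-yn-2-ol | C#C[C@H](C)O | starting material
4 | (2S)-but-3-yn-2-yl methanesulfonate | C#C[C@H](C)OS(C)(=O)=O | intermediate
5 | ethyl[(M)-buta-1,2-dien-1-yl]zinc (allenylzinc reagent) | CC[Zn]C([H])=[C@]=C([H])C | intermediate
6 | (3R,4S)-7,7-dimethoxy-3-methylhept-1-yn-4-ol | C#C[C@@H](C)[C@@H](O)CCC(OC)OC | intermediate
7 | tert-butyl{[(3R,4S)-7,7-dimethoxy-3-methylhept-1-yn-4-yl]oxy}dimethylsilane | C#C[C@@H](C)[C@@H](O[Si](C)(C)C(C)(C)C)CCC(OC)OC | intermediate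
8 | oxirane | C1CO1 | starting material
9 | lithium acetylide of 7 | [Li]C#C[C@@H](C)[C@@H](O[Si](C)(C)C(C)(C)C)CCC(OC)OC | intermediate
10 | (5R,6S)-6-[(tert-butyldimethylsilyl)oxy]-9,9-dimethoxy-5-methylnon-3-yn-1-ol | OCCC#C[C@@H](C)[C@@H](O[Si](C)(C)C(C)(C)C)CCC(OC)OC | intermediate
11 | cyclic alkenylmagnesium alkoxide from syn addition of Me–Mg across C5≡C6 of 10 (five-membered O–Mg–C6 chelate, Mg on C6 cis to the new C5 methyl) | [Mg]1OCC/C1=C(/C)[C@@H](C)[C@@H](O[Si](C)(C)C(C)(C)C)CCC(OC)OC | intermediate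
12 | (3Z,5R,6S)-6-[(tert-butyldimethylsilyl)oxy]-9,9-dimethoxy-4,5-dimethylnon-3-en-1-ol | OCC/C=C(/C)[C@@H](C)[C@@H](O[Si](C)(C)C(C)(C)C)CCC(OC)OC | intermediate
13 | (4S,5R,6Z)-4-[(tert-butyldimethylsilyl)oxy]-9-hydroxy-5,6-dimethylnon-6-enal | OCC/C=C(/C)[C@@H](C)[C@@H](O[Si](C)(C)C(C)(C)C)CCC=O | intermediate
14 | diethyl [(phenylsulfonyl)methyl]phosphonate | CCOP(=O)(CS(=O)(=O)c1ccccc1)OCC | starting material
15 | lithiated diethyl [(phenylsulfonyl)methyl]phosphonate | [Li]C(P(=O)(OCC)OCC)S(=O)(=O)c1ccccc1 | intermediate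
16 | (3Z,5R,6S,9E)-6-[(tert-butyldimethylsilyl)oxy]-4,5-dimethyl-10-(phenylsulfonyl)deca-3,9-dien-1-ol | OCC/C=C(/C)[C@@H](C)[C@@H](O[Si](C)(C)C(C)(C)C)CC/C=C/S(=O)(=O)c1ccccc1 | intermediate
17 | (3Z,5R,6S,9E)-6-[(tert-butyldimethylsilyl)oxy]-4,5-dimethyl-10-(phenylsulfonyl)deca-3,9-dienal | O=CC/C=C(/C)[C@@H](C)[C@@H](O[Si](C)(C)C(C)(C)C)CC/C=C/S(=O)(=O)c1ccccc1 | intermediate
18 | (1E,3Z,5R,6S,9E)-6-[(tert-butyldimethylsilyl)oxy]-4,5-dimethyl-10-(phenylsulfonyl)-1-[(triethylsilyl)oxy]deca-1,3,9-triene | CC[Si](CC)(CC)O/C=C/C=C(/C)[C@@H](C)[C@@H](O[Si](C)(C)C(C)(C)C)CC/C=C/S(=O)(=O)c1ccccc1 | intermediate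
19 | (1R,2S,4aR,5R,6S,8aS)-6-[(tert-butyldimethylsilyl)oxy]-4a,5-dimethyl-1-(phenylsulfonyl)-2-[(triethylsilyl)oxy]-1,2,4a,5,6,7,8,8a-octahydronaphthalene (cis-fused; sulfonyl, silyloxy, angular methyl and ring-fusion H on one face) | CC(C)(C)[Si](C)(C)O[C@H]1CC[C@@H]2[C@@H](S(=O)(=O)c3ccccc3)[C@@H](O[Si](CC)(CC)CC)C=C[C@]2(C)[C@H]1C | intermediate
20 | (1R,2S,4aR,5R,6S,8aS)-4a,5-dimethyl-1-(phenylsulfonyl)-1,2,4a,5,6,7,8,8a-octahydronaphthalene-2,6-diol | O[C@H]1CC[C@@H]2[C@@H](S(=O)(=O)c3ccccc3)[C@@H](O)C=C[C@]2(C)[C@H]1C | intermediate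
21 | (1R,4aR,5R,6S,8aS)-6-hydroxy-4a,5-dimethyl-1-(phenylsulfonyl)-4a,5,6,7,8,8a-hexahydronaphthalen-2(1H)-one | O[C@H]1CC[C@@H]2[C@@H](S(=O)(=O)c3ccccc3)C(=O)C=C[C@]2(C)[C@H]1C | intermediate
22 | (4aR,5R,6S,8aR)-6-hydroxy-4a,5-dimethyl-4a,5,6,7,8,8a-hexahydronaphthalen-2(1H)-one | O[C@H]1CC[C@@H]2CC(=O)C=C[C@]2(C)[C@H]1C | intermediate
23 | angelic acid, (2Z)-2-methylbut-2-enoic acid | C/C=C(/C)C(=O)O | starting material
24 | (2Z)-2-methylbut-2-enoic 2,4,6-trichlorobenzoic anhydride | C/C=C(/C)C(=O)OC(=O)c1c(Cl)cc(Cl)cc1Cl | intermediate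
25 | (1R,2S,4aR,8aR)-1,8a-dimethyl-6-oxo-1,2,3,4,4a,5,6,8a-octahydronaphthalen-2-yl (2Z)-2-methylbut-2-enoate | C/C=C(/C)C(=O)O[C@H]1CC[C@@H]2CC(=O)C=C[C@]2(C)[C@H]1C | intermediate
26 | (1R,2S,4aR,8aS)-7-iodo-1,8a-dimethyl-6-oxo-1,2,3,4,4a,5,6,8a-octahydronaphthalen-2-yl (2Z)-2-methylbut-2-enoate | C/C=C(/C)C(=O)O[C@H]1CC[C@@H]2CC(=O)C(I)=C[C@]2(C)[C@H]1C | intermediate
27 | methyl 2-chloropropanoate (racemic) | COC(=O)C(C)Cl | starting material
28 | methyl (2R)-2-[(4aR,7S,8R,8aR)-8,8a-dimethyl-7-{[(2Z)-2-methylbut-2-enoyl]oxy}-3-oxo-3,4,4a,5,6,7,8,8a-octahydronaphthalen-2-yl]propanoate | C/C=C(/C)C(=O)O[C@H]1CC[C@@H]2CC(=O)C([C@@H](C)C(=O)OC)=C[C@]2(C)[C@H]1C | target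

**Step count**
Total: 17 steps. Longest linear sequence: 16 steps (1 → 2 → 6 → … → 28; the branch from 3 is equally long).

**Steps most likely to fail**

1. Step 17 (proposed new method). The catalyst may not override the chiral substrate in setting C11, the C–I bond may be reduced without coupling, or C11 may epimerise in the product. Fallback with known chemistry, from 26 back to 28: methyl 2-bromopropanoate (CC(Br)C(=O)OC) and activated Zn in THF give the Reformatsky reagent bromo(1-methoxy-1-oxopropan-2-yl)zinc F1. This is coupled with 26 under Negishi conditions (Pd(PPh3)4, THF, rt to 50 °C). The C7–C11 bond forms without stereocontrol, so 28 is expected together with its C11 epimer methyl (2S)-2-[(4aR,7S,8R,8aR)-8,8a-dimethyl-7-{[(2Z)-2-methylbut-2-enoyl]oxy}-3-oxo-3,4,4a,5,6,7,8,8a-octahydronaphthalen-2-yl]propanoate F2. The two are separated by preparative HPLC, and F2 is re-equilibrated at C11 with a catalytic amine base and separated again.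

2. Step 11 (key step). The cycloaddition of the (Z)-diene may be slow enough for the 1,5-hydrogen shift from C4 to C8 to compete, which would destroy the C4 centre and the diene. Any (1Z) enol ether isomer cannot cyclise, the dienol ether may hydrolyse, and facial selectivity may be eroded by the pseudo-axial C3 silyloxy group. Fallback, from 17 back to 20: KN(SiMe3)2 in THF at −78 °C converts 17 into the potassium dienolate potassium (1E,3Z,5R,6S,9E)-6-[(tert-butyldimethylsilyl)oxy]-4,5-dimethyl-10-(phenylsulfonyl)deca-1,3,9-trien-1-olate F3. Its oxyanion-accelerated intramolecular cycloaddition forms the same C5–C10 and C8–C9 bonds (in the stepwise limit, vinylogous Michael addition of C5 to C10, then aldol closure of the C9 sulfonyl carbanion on C8). It should run between −78 and −20 °C, far below the temperature of the hydrogen shift. A cold acetic acid quench gives (1R,2S,4aR,5R,6S,8aS)-6-[(tert-butyldimethylsilyl)oxy]-4a,5-dimethyl-1-(phenylsulfonyl)-1,2,4a,5,6,7,8,8a-octahydronaphthalen-2-ol F4, and Bu4NF/AcOH then gives 20. Any C8 or C9 epimer would converge at 22, where both centres are erased.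

3. Step 6. Carbometalation may be sluggish at the alkyne carbon next to the branched C4 centre, or regiocontrol may be lost, or the alkyne may be reduced. Fallback, from 7 back to 12, sets the (Z)-alkene by cuprate syn-addition to an ynoate. n-BuLi then methyl chloroformate gives methyl (4R,5S)-5-[(tert-butyldimethylsilyl)oxy]-8,8-dimethoxy-4-methyloct-2-ynoate F5. Me2CuLi in THF at −78 °C with a cold protic quench gives methyl (2Z,4R,5S)-5-[(tert-butyldimethylsilyl)oxy]-8,8-dimethoxy-3,4-dimethyloct-2-enoate F6. i-Bu2AlH gives (2Z,4R,5S)-5-[(tert-butyldimethylsilyl)oxy]-8,8-dimethoxy-3,4-dimethyloct-2-en-1-ol F7, and MnO2 gives (2Z,4R,5S)-5-[(tert-butyldimethylsilyl)oxy]-8,8-dimethoxy-3,4-dimethyloct-2-enal F8. Wittig methylenation (Ph3P=CH2, THF, −78 to 0 °C) gives tert-butyl{[(4S,5R,6Z)-1,1-dimethoxy-5,6-dimethylnona-6,8-dien-4-yl]oxy}dimethylsilane F9. Hydroboration of the terminal diene carbon with disiamylborane and oxidation with H2O2/NaOH then gives 12.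

Further compounds
F1 | step 17 | bromo(1-methoxy-1-oxopropan-2-yl)zinc | COC(=O)C(C)[Zn]Br
F2 | step 17 | methyl (2S)-2-[(4aR,7S,8R,8aR)-8,8a-dimethyl-7-{[(2Z)-2-methylbut-2-enoyl]oxy}-3-oxo-3,4,4a,5,6,7,8,8a-octahydronaphthalen-2-yl]propanoate | C/C=C(/C)C(=O)O[C@H]1CC[C@@H]2CC(=O)C([C@H](C)C(=O)OC)=C[C@]2(C)[C@H]1C
F3 | step 11 | potassium (1E,3Z,5R,6S,9E)-6-[(tert-butyldimethylsilyl)oxy]-4,5-dimethyl-10-(phenylsulfonyl)deca-1,3,9-trien-1-olate | [K+].[O-]/C=C/C=C(/C)[C@@H](C)[C@@H](O[Si](C)(C)C(C)(C)C)CC/C=C/S(=O)(=O)c1ccccc1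
F4 | step 11 | (1R,2S,4aR,5R,6S,8aS)-6-[(tert-butyldimethylsilyl)oxy]-4a,5-dimethyl-1-(phenylsulfonyl)-1,2,4a,5,6,7,8,8a-octahydronaphthalen-2-ol | CC(C)(C)[Si](C)(C)O[C@H]1CC[C@@H]2[C@@H](S(=O)(=O)c3ccccc3)[C@@H](O)C=C[C@]2(C)[C@H]1C
F5 | step 6 | methyl (4R,5S)-5-[(tert-butyldimethylsilyl)oxy]-8,8-dimethoxy-4-methyloct-2-ynoate | COC(=O)C#C[C@@H](C)[C@@H](O[Si](C)(C)C(C)(C)C)CCC(OC)OC
F6 | step 6 | methyl (2Z,4R,5S)-5-[(tert-butyldimethylsilyl)oxy]-8,8-dimethoxy-3,4-dimethyloct-2-enoate | COC(=O)/C=C(/C)[C@@H](C)[C@@H](O[Si](C)(C)C(C)(C)C)CCC(OC)OC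
F7 | step 6 | (2Z,4R,5S)-5-[(tert-butyldimethylsilyl)oxy]-8,8-dimethoxy-3,4-dimethyloct-2-en-1-ol | OC/C=C(/C)[C@@H](C)[C@@H](O[Si](C)(C)C(C)(C)C)CCC(OC)OC
F8 | step 6 | (2Z,4R,5S)-5-[(tert-butyldimethylsilyl)oxy]-8,8-dimethoxy-3,4-dimethyloct-2-enal | O=C/C=C(/C)[C@@H](C)[C@@H](O[Si](C)(C)C(C)(C)C)CCC(OC)OC
F9 | step 6 | tert-butyl{[(4S,5R,6Z)-1,1-dimethoxy-5,6-dimethylnona-6,8-dien-4-yl]oxy}dimethylsilane | C=C/C=C(/C)[C@@H](C)[C@@H](O[Si](C)(C)C(C)(C)C)CCC(OC)OC
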